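The charge of free catalyst is tied to the charge of substrate at 1.1 mol% in each flask below, and every turn gives the catalyst back, so a richer flask also runs on more catalyst.

| flask | substrate | free catalyst | time |
|---|---|---|---|
| zeta | 0.015 M | 1.1 mol% | 5.0 min |
| delta | 0.020 M | 1.1 mol% | 5.0 min |
| eta | 0.030 M | 1.1 mol% | 5.0 min |
| theta | 0.050 M | 1.1 mol% | 5.0 min |
| epsilon | 0.080 M | 1.1 mol% | 5.0 min |

    target → over-reaction product (k1 = 0.025 /s)
    catalyst intermediate B → free catalyst + target (k2 = 640 /s)
    catalyst intermediate A ⇌ catalyst intermediate B (K3 = 2.6, k3 = 190 /s)
    substrate + free catalyst → catalyst intermediate A (k4 = 150 /M/s)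

- [target] at the end for zeta, delta, eta, theta, epsilon, in this order
- the course of these numbers from the first flask to the last (rises, then falls / falls, then rises / falls all the way / rises all the way / hardly changes)

Even in epsilon a free catalyst is captured at 12.0 /s, slower than intermediate A moves on at 190 /s, so I count the catalyst as free. Substrate then decays pseudo-first-order with a feed constant f, the capture constant times the loading times the charge c, and target is lost with L = 0.025 /s. The quantity to carry is the feed ratio r = f/L, feed constant over loss constant. With 0.0248 /s in zeta, r is 0.990; with 0.0495 /s in eta it is 1.98; with 0.132 /s in epsilon it is 5.28.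

In powers of ten, target made early falls by 3.26 over the run. Substrate falls by 3.22 in zeta and 17.2 in epsilon. There are two ways to reckon the end value T at time t:

Tail: T = c · f/(f − L) · e^(−Lt)

Level race: T = c · f t · e^(−mt), with m the mean of f and L

In epsilon the tail gives 0.0546 mM, while the level race gives 1.88 × 10⁻¹⁰ M. The race cheats here, since it charges target with a loss constant m of 0.0785 /s, faster than the L that target made in the first seconds suffers.

In zeta they part the other way. Its f is smaller than L, so the tail's factor is −99.0 and T comes out negative, which cannot stand. The tail cheats here, since substrate and target fall at nearly one pace. The race gives 0.0640 mM.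

Since c grows with f, the tail's c · f/(f − L) is lowest where f is twice L, at a charge of 0.0303 M. Eta stands there, with 0.0335 mM. Delta, with f = 0.0330 /s, lies near L, so I take the tail less its unspent part, T = c · f/(f − L) · (e^(−Lt) − e^(−ft)), which gives 0.0415 mM. Theta, with f = 0.0825 /s, takes the plain tail at 0.0397 mM. The turning charge lies between zeta's and epsilon's, so I commit to a row that falls, then rises.

The forecast gave 6.400 × 10⁻⁵ M, 4.200 × 10⁻⁵ M, 3.400 × 10⁻⁵ M, 4.000 × 10⁻⁵ M, 5.500 × 10⁻⁵ M, so falls, then rises, holding that “dilute flasks gain from still-late formation while concentrated flasks gain from a larger starting amount”.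

The simulation gives 6.48 × 10⁻⁵ M, 4.20 × 10⁻⁵ M, 3.39 × 10⁻⁵ M, 4.01 × 10⁻⁵ M, 5.51 × 10⁻⁵ M, so falls, then rises, turning at 0.030 M. In epsilon >99.9% of the catalyst is free after 1.50 min, and the way back from intermediate B to intermediate A makes no difference to its target.

The largest single effect is the loss of target: without that step epsilon ends with 0.0800 M of target, not 5.51 × 10⁻⁵ M. The feed ratio then tells which flask keeps feeding. Zeta, at 0.990, still holds 0.0606% of its substrate at the end, and epsilon, at 5.28, holds 0%. Eta, at 1.98, sits lowest, with 3.39 × 10⁻⁵ M of target.

(The numbers of this flask are assumed, and the outcome is calculated.)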